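**Plan**
- Retrosynthesis: the two benzyl ethers (5-O and 4'-O) are cut last. The oxocine ring is then cut at both ends at once, C3–CH2 and O–C(CH3)2, giving a 3-unsubstituted 2'-hydroxyflavone and a C5 tertiary allylic carbonate. The pyranone is cut at O1–C2 and C2–C3, giving a ring-A acetophenone and a ring-B salicylate ester.
- Enabling feature: the 2'-oxygen of ring B, C2', C1', C2 and C3–H of the pyranone (ring C) form a 2-alkenylphenol. O and C3–H are 1,5-related and cis across C2=C3, so one metal can bridge them in a six-membered ring, and the three-carbon backbone of a prenyl unit then bridges them as the eight-membered ring.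
- Forward order: ring-A ketone plus ring-B ester give the 1,3-diketone, then ring C, then the oxocine ring by one-pot hydroxyl-directed C3–H prenylation and cycloetherification, then debenzylation.
- Stereochemistry: the target has no stereocenter; the questions are site selectivity (C3 against the electron-rich arene positions) and which hydroxyl is free at which stage.

Key step: step 7

Remark: flavone numbering is used throughout (ring A = benzo ring of the chromone, ring C = pyranone, ring B = 2-aryl group with positions 2'–6').

**Step 1**
Reactants: 1 methyl 2,4-dihydroxybenzoate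
Product: 2 methyl 4-(benzyloxy)-2-hydroxybenzoate
Conditions: BnBr (1.05 equiv), K2CO3, acetone, reflux
Reagents that add atoms: benzyl bromide, BrCc1ccccc1
Why: Williamson ether synthesis; the 2-hydroxyl is hydrogen-bonded to the ester carbonyl and much less nucleophilic, so only the 4-hydroxyl should be alkylated.

**Step 2**
Reactants: 2 methyl 4-(benzyloxy)-2-hydroxybenzoate
Product: 3 methyl 4-(benzyloxy)-2-(methoxymethoxy)benzoate
Conditions: NaH, DMF, 0 °C; MOMCl, 0 to 23 °C
Reagents that add atoms: chloromethyl methyl ether, COCCl
Why: full deprotonation breaks the hydrogen bond and O-alkylation of the phenoxide gives the MOM acetal, a protecting group orthogonal to the benzyl ethers.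

**Step 3**
Reactants: 4 1-(2,6-dihydroxy-4-methoxyphenyl)ethanone
Product: 5 1-[2-(benzyloxy)-6-hydroxy-4-methoxyphenyl]ethanone
Conditions: BnBr (1.0 equiv), K2CO3, acetone, reflux
Reagents that add atoms: benzyl bromide, BrCc1ccccc1
Why: Williamson ether synthesis; the two hydroxyls are equivalent, and after the first alkylation the remaining one is locked in the chelate to the acetyl carbonyl, so the mono-ether should be formed.

**Step 4**
Reactants: 5 1-[2-(benzyloxy)-6-hydroxy-4-methoxyphenyl]ethanone; 3 methyl 4-(benzyloxy)-2-(methoxymethoxy)benzoate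
Product: 6 1-[2-(benzyloxy)-6-hydroxy-4-methoxyphenyl]-3-[4-(benzyloxy)-2-(methoxymethoxy)phenyl]propane-1,3-dione
Conditions: LiN(SiMe3)2 (3.5 equiv), THF, −78 °C; then 3, −78 to 23 °C; AcOH quench
Reagents that add atoms: none
Why: crossed Claisen condensation of the phenoxide–enolate dianion of 5 with the non-enolisable ester 3, driven by deprotonation of the 1,3-diketone by the third equivalent of base; this forms the future C2–C3 bond.

**Step 5**
Reactants: 6 1-[2-(benzyloxy)-6-hydroxy-4-methoxyphenyl]-3-[4-(benzyloxy)-2-(methoxymethoxy)phenyl]propane-1,3-dione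
Product: 8 5-(benzyloxy)-2-[4-(benzyloxy)-2-hydroxyphenyl]-7-methoxy-4H-chromen-4-one, via MOM-protected flavone 7 (not isolated)
Conditions: HCl (3 M in MeOH), 55 °C
Reagents that add atoms: none
Why: acid-catalysed cyclodehydration of an o-hydroxyaryl 1,3-diketone (flavone synthesis), in which the ring-A hydroxyl should add to the less hindered ring-B carbonyl and water is lost, followed by solvolysis of the MOM acetal in methanol, which frees the 2'-hydroxyl while the benzyl ethers should survive dilute methanolic acid.

**Step 6**
Reactants: 9 2-methylbut-3-en-2-ol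
Product: 10 methyl 2-methylbut-3-en-2-yl carbonate
Conditions: n-BuLi, THF, 0 °C; ClCO2Me, 0 to 23 °C
Reagents that add atoms: methyl chloroformate, COC(=O)Cl
Why: acylation of the lithium alkoxide of a tertiary alcohol with a chloroformate (carbonate formation), which turns the hydroxyl into a leaving group for beta-oxygen elimination.

**Step 7**
Reactants: 8 5-(benzyloxy)-2-[4-(benzyloxy)-2-hydroxyphenyl]-7-methoxy-4H-chromen-4-one; 10 methyl 2-methylbut-3-en-2-yl carbonate
Product: 12 5,4'-di-O-benzylcyclointegrin, via 3-prenyl-2'-hydroxyflavone 11 (not isolated)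
Conditions: [Cp*Rh(MeCN)3](SbF6)2 (5 mol %), NaO2CCMe3 (20 mol %), 10 (1.2 equiv), ClCH2CH2Cl, 40 °C; then CF3SO3H (40 mol %), 0 to 23 °C
Reagents that add atoms: none
Why: Proposed new method: the free 2'-hydroxyl of 8 binds the cationic Cp*Rh centre (trivalent rhodium) and, by carboxylate-assisted concerted metalation–deprotonation, delivers it to the only C–H bond that closes a six-membered oxarhodacycle, the C3–H of ring C, which lies cis to ring B across C2=C3. The vinyl group of 10 then inserts with C3 bonding to the terminal CH2, and beta-oxygen elimination of methyl carbonate (lost as CO2 and methanol) should release the 3-prenyl phenol 11 and return trivalent rhodium without an external oxidant. Triflic acid added to the same flask should protonate the trisubstituted alkene of 11 at its CH carbon, and the tertiary cation is captured by the 2'-oxygen in an 8-endo-trig (Markovnikov) closure that forms the oxocine ring; no stereocenter is created. The closest known reaction types are the Cp*Rh-catalysed C–H allylation with allylic carbonates, the hydroxyl-directed alkenyl C–H annulations of 2-alkenylphenols, and the acid-catalysed cyclisation of ortho-prenylphenols to 2,2-dimethylchromans. The step needs site selectivity for C3 over the electron-rich C6, C8, C3' and C5' positions, which chelation should secure because no other C–H bond can reach rhodium from the phenoxide through a five- or six-membered ring, and because the near-neutral first stage should not ionise the carbonate. It also needs capture of the cation by the 2'-oxygen and not by the C4 carbonyl oxygen, which is expected because carbonyl capture gives only a 4-alkoxybenzopyrylium ion that cannot lose a proton and reverts; the benzyl ethers keep the 5- and 4'-oxygens from chelating rhodium or trapping the cation.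

**Step 8**
Reactants: 12 5,4'-di-O-benzylcyclointegrin
Product: 13 cyclointegrin
Conditions: H2 (1 atm), Pd/C (10 wt %), EtOAc–MeOH, 23 °C
Reagents that add atoms: none
Why: hydrogenolysis of the two aryl benzyl ethers; the tetrasubstituted, push–pull C2=C3 bond of the chromone and the tertiary alkyl aryl ether should be inert under these conditions.

**Compound list**
1 | methyl 2,4-dihydroxybenzoate | COC(=O)c1ccc(O)cc1O | starting material
2 | methyl 4-(benzyloxy)-2-hydroxybenzoate | COC(=O)c1ccc(OCc2ccccc2)cc1O | intermediate
3 | methyl 4-(benzyloxy)-2-(methoxymethoxy)benzoate | COCOc1cc(OCc2ccccc2)ccc1C(=O)OC | intermediate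
4 | 1-(2,6-dihydroxy-4-methoxyphenyl)ethanone | CC(=O)c1c(O)cc(OC)cc1O | starting material
5 | 1-[2-(benzyloxy)-6-hydroxy-4-methoxyphenyl]ethanone | CC(=O)c1c(O)cc(OC)cc1OCc1ccccc1 | intermediate
6 | 1-[2-(benzyloxy)-6-hydroxy-4-methoxyphenyl]-3-[4-(benzyloxy)-2-(methoxymethoxy)phenyl]propane-1,3-dione | COCOc1cc(OCc2ccccc2)ccc1C(=O)CC(=O)c1c(O)cc(OC)cc1OCc1ccccc1 | intermediate
7 | 5-(benzyloxy)-2-[4-(benzyloxy)-2-(methoxymethoxy)phenyl]-7-methoxy-4H-chromen-4-one (MOM-protected flavone, formed in the flask in step 5) | COCOc1cc(OCc2ccccc2)ccc1-c1cc(=O)c2c(OCc3ccccc3)cc(OC)cc2o1 | intermediate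
8 | 5-(benzyloxy)-2-[4-(benzyloxy)-2-hydroxyphenyl]-7-methoxy-4H-chromen-4-one | COc1cc(OCc2ccccc2)c2c(=O)cc(-c3ccc(OCc4ccccc4)cc3O)oc2c1 | intermediate
9 | 2-methylbut-3-en-2-ol | CC(C)(O)C=C | starting material
10 | methyl 2-methylbut-3-en-2-yl carbonate | COC(=O)OC(C)(C)C=C | intermediate
11 | 5-(benzyloxy)-2-[4-(benzyloxy)-2-hydroxyphenyl]-7-methoxy-3-(3-methylbut-2-en-1-yl)-4H-chromen-4-one (3-prenyl-2'-hydroxyflavone, formed in the flask in step 7) | COc1cc(OCc2ccccc2)c2c(=O)c(CC=C(C)C)c(-c3ccc(OCc4ccccc4)cc3O)oc2c1 | intermediate
12 | 5,4'-di-O-benzylcyclointegrin: the 7-methoxyflavone whose C3 and 2'-oxygen are bridged by CH2CH2C(CH3)2 in an eight-membered oxocine ring, with benzyl ethers on the 5- and 4'-oxygens | COc1cc(OCc2ccccc2)c2c(=O)c3c(oc2c1)-c1ccc(OCc2ccccc2)cc1OC(C)(C)CC3 | intermediate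
13 | cyclointegrin: 5,4'-dihydroxy-7-methoxyflavone whose C3 and 2'-oxygen are bridged by CH2CH2C(CH3)2 (achiral) | COc1cc(O)c2c(=O)c3c(oc2c1)-c1ccc(O)cc1OC(C)(C)CC3 | target

**Summary**
Total step count: 8. Longest linear sequence: 6 steps (steps 1, 2, 4, 5, 7, 8).

Steps most likely to fail:

1. Step 7 (Proposed new method). The rhodium stage may stall if the phenoxide binds the metal but the C3–H bond next to the carbonyl is not cleaved. The carbonate may also ionise and prenylate the alkoxy-rich rings without direction. In the acid stage the tertiary cation may be lost to elimination or intermolecular alkylation before the eight-membered ring closes. Fallback with known chemistry, setting out from 6: the central carbon of the diketone is C-alkylated with prenyl bromide (K2CO3, acetone, reflux) to give the 2-prenyl-1,3-diketone F1. HCl in MeOH at 55 °C then closes the pyranone and removes the MOM group to give 11, which is isolated this time. Finally p-TsOH·H2O in toluene at 80 °C effects the cycloetherification, and the route is rejoined at 12.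

2. Step 5. The MOM acetal may be lost before the pyranone closes, which would let the ring-B hydroxyl close onto the ring-A carbonyl and give the isomeric chromone; the peri benzyl ether may also be cleaved by acid. Fallback, setting out from 2: the 2-hydroxyl is protected with allyl bromide (K2CO3, DMF, 60 °C) as the acid-stable allyl ether F2. Claisen condensation of F2 with 5 (LiN(SiMe3)2, THF) gives the allyl-protected diketone F3. Cyclodehydration (p-TsOH·H2O, toluene, 80 °C) gives the 2'-O-allyl flavone F4, in which only the ring-A hydroxyl was available for closure. Deallylation with Pd(PPh3)4 (zerovalent palladium) and morpholine in THF returns to the route at 8.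

3. Step 4. Acylation of the hindered dianion by the electron-rich, ortho-substituted ester may be slow, so that proton transfer simply returns the ketone. Fallback, setting out from 3 and 5: the ester is saponified (LiOH, THF–H2O) to the benzoic acid F5. F5 is coupled with the phenol of 5 (EDC·HCl, DMAP, CH2Cl2) to give the aryl ester F6. Baker–Venkataraman rearrangement (KOH, pyridine, 50 °C) moves the acyl group from oxygen to carbon, and the route is rejoined at 6.

**Further compounds**
F1 | step 7 | 1-[2-(benzyloxy)-6-hydroxy-4-methoxyphenyl]-3-[4-(benzyloxy)-2-(methoxymethoxy)phenyl]-2-(3-methylbut-2-en-1-yl)propane-1,3-dione | COCOc1cc(OCc2ccccc2)ccc1C(=O)C(CC=C(C)C)C(=O)c1c(O)cc(OC)cc1OCc1ccccc1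
F2 | step 5 | methyl 2-(allyloxy)-4-(benzyloxy)benzoate | C=CCOc1cc(OCc2ccccc2)ccc1C(=O)OC
F3 | step 5 | 1-[2-(allyloxy)-4-(benzyloxy)phenyl]-3-[2-(benzyloxy)-6-hydroxy-4-methoxyphenyl]propane-1,3-dione | C=CCOc1cc(OCc2ccccc2)ccc1C(=O)CC(=O)c1c(O)cc(OC)cc1OCc1ccccc1
F4 | step 5 | 2-[2-(allyloxy)-4-(benzyloxy)phenyl]-5-(benzyloxy)-7-methoxy-4H-chromen-4-one | C=CCOc1cc(OCc2ccccc2)ccc1-c1cc(=O)c2c(OCc3ccccc3)cc(OC)cc2o1
F5 | step 4 | 4-(benzyloxy)-2-(methoxymethoxy)benzoic acid | COCOc1cc(OCc2ccccc2)ccc1C(=O)O
F6 | step 4 | 2-acetyl-3-(benzyloxy)-5-methoxyphenyl 4-(benzyloxy)-2-(methoxymethoxy)benzoate | COCOc1cc(OCc2ccccc2)ccc1C(=O)Oc1cc(OC)cc(OCc2ccccc2)c1C(C)=O
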